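**Strategy.** The six carbons of ring A (C4a, C5, C6, C7, C8, C8a) carry oxygen on every second atom: hydroxyls at C5 and C7 and the ring oxygen at C8a. C5–C8 can therefore come from a 1,1,3-trioxygenated butadiene and C4a=C8a from the enone of a 2-aryl-2,3-dihydropyran-4-one in which C2 is already S. One Diels–Alder reaction of 1-methoxy-1,3-bis(trimethylsilyloxy)butadiene with the 5-phenylsulfinyl pyranone forms C4a–C5 and C8–C8a, and loss of benzenesulfenic acid and methanol aromatises ring A in the same flask. Because the prenyl alkene would not tolerate electrophilic sulfur reagents, the sulfinyl pyranone is built from a sulfoxide building block: enantioselective acetate aldol, acylation of lithiated methyl phenyl sulfoxide, then formylative ring closure.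

Key step: step 9

Assumption: (S)-BINOL/Ti(OiPr)4 is taken to direct the nucleophile to the Si face of the aryl aldehyde (the sense seen in allylations with this catalyst), which gives the S carbinol; should a chiral HPLC check of compound 8 against the racemate show the opposite sense, (R)-BINOL is used with no other change.

**Step 1**
Reactants: 1 3,4-dihydroxybenzaldehyde; 2 1-bromo-3-methylbut-2-ene (prenyl bromide)
Product: 3 3-hydroxy-4-(3-methylbut-2-enyloxy)benzaldehyde
Conditions: NaHCO3 (1.5 equiv), NaI (cat.), DMF, 40 °C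
Reagents that add atoms: none
Why: Williamson etherification in which the weak base ionises only the more acidic 4-OH (para to the formyl group), so the prenyl group should go to O-4 and leave O-3 free.

**Step 2**
Reactants: 3 3-hydroxy-4-(3-methylbut-2-enyloxy)benzaldehyde
Product: 4 3-(tert-butyldimethylsilyloxy)-4-(3-methylbut-2-enyloxy)benzaldehyde
Conditions: TBSCl, imidazole, CH2Cl2, rt
Reagents that add atoms: tert-butyldimethylsilyl chloride (TBSCl), CC(C)(C)[Si](C)(C)Cl
Why: Imidazole-promoted silylation of a phenol gives an aryl silyl ether that tolerates the Lewis-acidic, low-temperature basic and thermal steps ahead and is removable by fluoride at the end.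

**Step 3**
Reactants: 5 S-tert-butyl thioacetate
Product: 6 1-(tert-butylsulfanyl)-1-(trimethylsilyloxy)ethene
Conditions: LDA, THF, −78 °C; then TMSCl, −78 °C → rt; distillation
Reagents that add atoms: chlorotrimethylsilane (TMSCl), C[Si](C)(C)Cl
Why: Kinetic enolisation of the thioester and O-silylation of the enolate give the silyl ketene thioacetal needed as the acetate nucleophile.

**Step 4**
Reactants: 4 3-(tert-butyldimethylsilyloxy)-4-(3-methylbut-2-enyloxy)benzaldehyde; 6 1-(tert-butylsulfanyl)-1-(trimethylsilyloxy)ethene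
Product: 8 S-tert-butyl (3S)-3-[3-(tert-butyldimethylsilyloxy)-4-(3-methylbut-2-enyloxy)phenyl]-3-hydroxypropanethioate, via O-trimethylsilyl aldol adduct 7 (not isolated)
Conditions: (S)-BINOL (20 mol%), Ti(OiPr)4 (20 mol%), 4 Å MS, Et2O, −20 °C; then 1 M HCl, THF, 0 °C
Reagents that add atoms: none
Why: Enantioselective Mukaiyama aldol addition in which the chiral BINOL–titanium complex exposes one face of the aldehyde (Si face assumed) and so sets the carbinol centre, the future C2, as S, while the brief cold acid treatment cleaves only the trimethylsilyl ether.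

**Step 5**
Reactants: 8 S-tert-butyl (3S)-3-[3-(tert-butyldimethylsilyloxy)-4-(3-methylbut-2-enyloxy)phenyl]-3-hydroxypropanethioate; 9 methyl phenyl sulfoxide (racemic)
Product: 10 (4S)-4-[3-(tert-butyldimethylsilyloxy)-4-(3-methylbut-2-enyloxy)phenyl]-4-hydroxy-1-(phenylsulfinyl)butan-2-one (both sulfur epimers)
Conditions: 9 (3.3 equiv), LDA (3.3 equiv), THF, −78 °C; then 8, −78 → −40 °C; AcOH quench
Reagents that add atoms: none
Why: Claisen-type acylation of α-lithiated methyl phenyl sulfoxide by the thioester, the classical entry to β-keto sulfoxides, in which the first equivalent of carbanion masks the hydroxyl as its alkoxide, the third is taken up by the acidic product, and the carbinol centre is not involved.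

**Step 6**
Reactants: 10 (4S)-4-[3-(tert-butyldimethylsilyloxy)-4-(3-methylbut-2-enyloxy)phenyl]-4-hydroxy-1-(phenylsulfinyl)butan-2-one; 11 N,N-dimethylformamide dimethyl acetal
Product: 13 (2S)-2-[3-(tert-butyldimethylsilyloxy)-4-(3-methylbut-2-enyloxy)phenyl]-5-(phenylsulfinyl)-2,3-dihydro-4H-pyran-4-one (both sulfur epimers), via aminomethylene ketone 12 (not isolated)
Conditions: 11 (1.2 equiv), toluene, rt; then AcOH (3 equiv), 40 °C
Reagents that add atoms: none
Why: Aminomethylenation of the methylene flanked by C=O and S=O followed by acid-assisted 6-endo addition–elimination of the hydroxyl with loss of dimethylamine closes the dihydropyranone, as known for δ-hydroxy β-keto esters and for the β-keto sulfoxides that give 3-sulfinylchromones; the C–O bond at the stereocentre is untouched, so C2 stays S.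

**Step 7**
Reactants: 14 methyl acetoacetate
Product: 15 methyl 3-(trimethylsilyloxy)but-2-enoate
Conditions: TMSCl, Et3N, hexane, rt
Reagents that add atoms: chlorotrimethylsilane (TMSCl), C[Si](C)(C)Cl
Why: O-silylation of the enol of a β-keto ester under amine base is a standard silyl enol ether formation.

**Step 8**
Reactants: 15 methyl 3-(trimethylsilyloxy)but-2-enoate
Product: 16 1-methoxy-1,3-bis(trimethylsilyloxy)buta-1,3-diene
Conditions: LDA, THF, −78 °C; then TMSCl, −78 → 0 °C; used freshly distilled
Reagents that add atoms: chlorotrimethylsilane (TMSCl), C[Si](C)(C)Cl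
Why: γ-Deprotonation of the vinylogous ester and O-silylation of the resulting dienolate give the electron-rich 1,1,3-trioxygenated diene.

**Step 9**
Reactants: 13 (2S)-2-[3-(tert-butyldimethylsilyloxy)-4-(3-methylbut-2-enyloxy)phenyl]-5-(phenylsulfinyl)-2,3-dihydro-4H-pyran-4-one; 16 1-methoxy-1,3-bis(trimethylsilyloxy)buta-1,3-diene
Product: 19 (2S)-2-[3-(tert-butyldimethylsilyloxy)-4-(3-methylbut-2-enyloxy)phenyl]-5,7-dihydroxy-2,3-dihydro-4H-chromen-4-one (3'-O-TBS monotesone A), via cis-fused sulfinyl cycloadduct 17 (not isolated), via bis-silylated ketal dihydroarene 18 (not isolated)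
Conditions: 16 (3 equiv), toluene, 0 °C → rt, then 70 °C; then 0.5 M HCl, THF, 0 °C
Reagents that add atoms: none
Why: In a polarised, asynchronous Diels–Alder reaction the CH2 terminus of the diene bonds to C6 of the pyranone, the β-carbon activated by both ketone and sulfinyl group, and the ketene-acetal carbon bonds to C5, giving the cis-fused adduct 17. Warming brings about syn-elimination of benzenesulfenic acid (sulfinyl group and angular hydrogen are cis), which restores C4a=C8a; cold aqueous acid then removes the trimethylsilyl groups, the hemiketal at C5 loses methanol and the dienone tautomerises to the 5,7-dihydroxyarene. The closest known reaction type is the Diels–Alder/sulfoxide-elimination aromatisation of oxygenated dienes with α-sulfinyl enones such as sulfinylquinones and 3-sulfinylchromones. Ring A closes as a six-membered carbocycle by [4+2] cycloaddition or, in the stepwise limit, by Mukaiyama–Michael addition followed by 6-(enolexo)-exo-trig acylation. No new stereocentre survives, since both ring-fusion centres of 17 are destroyed on aromatisation, so neither facial selectivity nor the sulfur configuration matters. The selectivities needed are regiochemistry, secured by the matched polarisation of the push–pull diene and the doubly activated enone, and retention of C2, secured by neutral, base-free conditions that neither enolise C3 nor open the benzylic C2–O bond.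

**Step 10**
Reactants: 19 (2S)-2-[3-(tert-butyldimethylsilyloxy)-4-(3-methylbut-2-enyloxy)phenyl]-5,7-dihydroxy-2,3-dihydro-4H-chromen-4-one
Product: 20 monotesone A, (2S)-5,7-dihydroxy-2-[3-hydroxy-4-(3-methylbut-2-enyloxy)phenyl]-2,3-dihydro-4H-chromen-4-one
Conditions: Bu4NF (1.1 equiv), AcOH (1.5 equiv), THF, 0 °C
Reagents that add atoms: none
Why: Fluoride-mediated cleavage of the aryl silyl ether, with the acetic acid buffer keeping the medium too weakly basic for retro-oxa-Michael opening of the flavanone to the chalcone, which would racemise C2.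

**Compound list**
1 | 3,4-dihydroxybenzaldehyde | O=Cc1ccc(O)c(O)c1 | starting material
2 | 1-bromo-3-methylbut-2-ene (prenyl bromide) | CC(C)=CCBr | starting material
3 | 3-hydroxy-4-(3-methylbut-2-enyloxy)benzaldehyde | CC(C)=CCOc1ccc(C=O)cc1O | intermediate
4 | 3-(tert-butyldimethylsilyloxy)-4-(3-methylbut-2-enyloxy)benzaldehyde | CC(C)=CCOc1ccc(C=O)cc1O[Si](C)(C)C(C)(C)C | intermediate
5 | S-tert-butyl thioacetate | CC(=O)SC(C)(C)C | starting material
6 | 1-(tert-butylsulfanyl)-1-(trimethylsilyloxy)ethene | C=C(O[Si](C)(C)C)SC(C)(C)C | intermediate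
7 | S-tert-butyl (3S)-3-[3-(tert-butyldimethylsilyloxy)-4-(3-methylbut-2-enyloxy)phenyl]-3-(trimethylsilyloxy)propanethioate (not isolated) | CC(C)=CCOc1ccc([C@@H](O[Si](C)(C)C)CC(=O)SC(C)(C)C)cc1O[Si](C)(C)C(C)(C)C | intermediate
8 | S-tert-butyl (3S)-3-[3-(tert-butyldimethylsilyloxy)-4-(3-methylbut-2-enyloxy)phenyl]-3-hydroxypropanethioate | CC(C)=CCOc1ccc([C@@H](O)CC(=O)SC(C)(C)C)cc1O[Si](C)(C)C(C)(C)C | intermediate
9 | methyl phenyl sulfoxide (racemic) | CS(=O)c1ccccc1 | starting material
10 | (4S)-4-[3-(tert-butyldimethylsilyloxy)-4-(3-methylbut-2-enyloxy)phenyl]-4-hydroxy-1-(phenylsulfinyl)butan-2-one (both sulfur epimers) | CC(C)=CCOc1ccc([C@@H](O)CC(=O)CS(=O)c2ccccc2)cc1O[Si](C)(C)C(C)(C)C | intermediate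
11 | N,N-dimethylformamide dimethyl acetal | COC(OC)N(C)C | starting material
12 | (5S)-5-[3-(tert-butyldimethylsilyloxy)-4-(3-methylbut-2-enyloxy)phenyl]-1-(dimethylamino)-5-hydroxy-2-(phenylsulfinyl)pent-1-en-3-one (not isolated; alkene geometry and sulfur configuration open) | CC(C)=CCOc1ccc([C@@H](O)CC(=O)C(=CN(C)C)S(=O)c2ccccc2)cc1O[Si](C)(C)C(C)(C)C | intermediate
13 | (2S)-2-[3-(tert-butyldimethylsilyloxy)-4-(3-methylbut-2-enyloxy)phenyl]-5-(phenylsulfinyl)-2,3-dihydro-4H-pyran-4-one (both sulfur epimers) | CC(C)=CCOc1ccc([C@@H]2CC(=O)C(S(=O)c3ccccc3)=CO2)cc1O[Si](C)(C)C(C)(C)C | intermediate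
14 | methyl acetoacetate | COC(=O)CC(C)=O | starting material
15 | methyl 3-(trimethylsilyloxy)but-2-enoate (geometry immaterial) | COC(=O)C=C(C)O[Si](C)(C)C | intermediate
16 | 1-methoxy-1,3-bis(trimethylsilyloxy)buta-1,3-diene (ketene-acetal geometry immaterial) | C=C(O[Si](C)(C)C)C=C(OC)O[Si](C)(C)C | intermediate
17 | (2S)-2-[3-(tert-butyldimethylsilyloxy)-4-(3-methylbut-2-enyloxy)phenyl]-5-methoxy-4a-(phenylsulfinyl)-5,7-bis(trimethylsilyloxy)-2,3,4a,5,8,8a-hexahydro-4H-chromen-4-one (not isolated; 4a/8a cis-fused, mixture at the ring-fusion face, C5 and sulfur) | CC(C)=CCOc1ccc([C@@H]2CC(=O)C3(S(=O)c4ccccc4)C(OC)(O[Si](C)(C)C)C=C(O[Si](C)(C)C)CC3O2)cc1O[Si](C)(C)C(C)(C)C | intermediate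
18 | (2S)-2-[3-(tert-butyldimethylsilyloxy)-4-(3-methylbut-2-enyloxy)phenyl]-5-methoxy-5,7-bis(trimethylsilyloxy)-2,3,5,8-tetrahydro-4H-chromen-4-one (not isolated; C5 epimers) | CC(C)=CCOc1ccc([C@@H]2CC(=O)C3=C(O2)CC(O[Si](C)(C)C)=CC3(OC)O[Si](C)(C)C)cc1O[Si](C)(C)C(C)(C)C | intermediate
19 | (2S)-2-[3-(tert-butyldimethylsilyloxy)-4-(3-methylbut-2-enyloxy)phenyl]-5,7-dihydroxy-2,3-dihydro-4H-chromen-4-one (3'-O-TBS monotesone A) | CC(C)=CCOc1ccc([C@@H]2CC(=O)c3c(O)cc(O)cc3O2)cc1O[Si](C)(C)C(C)(C)C | intermediate
20 | monotesone A, (2S)-5,7-dihydroxy-2-[3-hydroxy-4-(3-methylbut-2-enyloxy)phenyl]-2,3-dihydro-4H-chromen-4-one | CC(C)=CCOc1ccc([C@@H]2CC(=O)c3c(O)cc(O)cc3O2)cc1O | target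

**Step count.** Total: 10 steps. Longest linear sequence: 7 steps (steps 1, 2, 4, 5, 6, 9, 10); steps 3 and 7–8 are side branches.

**Steps most likely to fail**

Step 9. After the first C–C bond forms, the enolate or silyl enol ether may expel the ring oxygen (retro-oxa-Michael ring opening) before ring A closes. Silyl transfer to the sulfinyl oxygen may divert the sulfoxide into Pummerer-type chemistry. Aromatisation with loss of silanol in place of methanol would leave the C5 oxygen methylated, and the liberated sulfenic acid may add to the prenyl alkene. The fallback is a chalcone route that sets out from 3 and comes back at 20. Compound 3 is protected with MOMCl/iPr2NEt to give 3-(methoxymethoxy)-4-(3-methylbut-2-enyloxy)benzaldehyde F1. Claisen–Schmidt condensation with commercial 2'-hydroxy-4',6'-bis(methoxymethoxy)acetophenone (KOH, EtOH, rt) gives the 2'-hydroxychalcone F2. NaOAc in refluxing EtOH closes it by oxa-Michael addition to the racemic tris-MOM flavanone F3. Kinetic resolution by asymmetric transfer hydrogenation with RuCl[(R,R)-TsDPEN](p-cymene) in HCO2H/Et3N, stopped near half conversion, should leave the (2S)-tris-MOM flavanone F4 and turn its enantiomer into the separable cis-(2R,4R)-flavan-4-ol F5. The three MOM ethers of F4 are then removed without protic acid, which the prenyl ether would not tolerate (TMSOTf, 2,2'-bipyridyl, CH3CN, 0 °C; then water), to give 20.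

Step 5. The strongly basic sulfinyl carbanion may enolise the thioester or cleave the lithium aldolate by retro-aldol fragmentation, with loss of material or of enantiopurity, and the thiolate released may attack the aryl silyl ether. The fallback builds the pyranone ring first; it sets out from 4 and comes back at 13. Compound 4 is combined with commercial (E)-1-methoxy-3-(trimethylsilyloxy)buta-1,3-diene under the same (S)-BINOL/Ti(OiPr)4 catalysis and the adduct is closed with a little TFA at 0 °C (formal hetero-Diels–Alder reaction). This should give (2S)-2-[3-(tert-butyldimethylsilyloxy)-4-(3-methylbut-2-enyloxy)phenyl]-2,3-dihydro-4H-pyran-4-one F6. Iodination at C5 with I2/pyridine in CH2Cl2 gives the 5-iodo pyranone F7. Palladium-catalysed C–S coupling with thiophenol (Pd2(dba)3, Xantphos, iPr2NEt, dioxane, 60 °C) gives the 5-phenylsulfanyl pyranone F8; a sulfenyl chloride is avoided because it would add to the prenyl alkene. Oxidation with mCPBA (1.0 equiv, CH2Cl2, −78 °C), which attacks sulfur faster than the trisubstituted alkene, gives 13.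

Step 4. The electron-rich aldehyde may react slowly, and facial selectivity may be insufficient for a single enantiomer. The fallback sets the stereocentre by reduction; it sets out from 4 and comes back at 10. Compound 4 is homologated with ethyl diazoacetate and catalytic SnCl2 in CH2Cl2 (Roskamp reaction) to ethyl 3-[3-(tert-butyldimethylsilyloxy)-4-(3-methylbut-2-enyloxy)phenyl]-3-oxopropanoate F9. Asymmetric transfer hydrogenation with RuCl[(S,S)-TsDPEN](p-cymene) in HCO2H/Et3N should give ethyl (3S)-3-[3-(tert-butyldimethylsilyloxy)-4-(3-methylbut-2-enyloxy)phenyl]-3-hydroxypropanoate F10. The sense follows the acetophenone model with the aryl group as the large substituent, and the alkene is inert to transfer hydrogenation. F10 is then acylated onto lithiated 9 under the conditions of step 5 to give 10.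

**Further compounds**
F1 | step 9 | 3-(methoxymethoxy)-4-(3-methylbut-2-enyloxy)benzaldehyde | CC(C)=CCOc1ccc(C=O)cc1OCOC
F2 | step 9 | (E)-1-[2-hydroxy-4,6-bis(methoxymethoxy)phenyl]-3-[3-(methoxymethoxy)-4-(3-methylbut-2-enyloxy)phenyl]prop-2-en-1-one | CC(C)=CCOc1ccc(/C=C/C(=O)c2c(O)cc(OCOC)cc2OCOC)cc1OCOC
F3 | step 9 | racemic 5,7-bis(methoxymethoxy)-2-[3-(methoxymethoxy)-4-(3-methylbut-2-enyloxy)phenyl]-2,3-dihydro-4H-chromen-4-one | CC(C)=CCOc1ccc(C2CC(=O)c3c(OCOC)cc(OCOC)cc3O2)cc1OCOC
F4 | step 9 | (2S)-5,7-bis(methoxymethoxy)-2-[3-(methoxymethoxy)-4-(3-methylbut-2-enyloxy)phenyl]-2,3-dihydro-4H-chromen-4-one | CC(C)=CCOc1ccc([C@@H]2CC(=O)c3c(OCOC)cc(OCOC)cc3O2)cc1OCOC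
F5 | step 9 | (2R,4R)-5,7-bis(methoxymethoxy)-2-[3-(methoxymethoxy)-4-(3-methylbut-2-enyloxy)phenyl]-3,4-dihydro-2H-chromen-4-ol | CC(C)=CCOc1ccc([C@H]2C[C@@H](O)c3c(OCOC)cc(OCOC)cc3O2)cc1OCOC
F6 | step 5 | (2S)-2-[3-(tert-butyldimethylsilyloxy)-4-(3-methylbut-2-enyloxy)phenyl]-2,3-dihydro-4H-pyran-4-one | CC(C)=CCOc1ccc([C@@H]2CC(=O)C=CO2)cc1O[Si](C)(C)C(C)(C)C
F7 | step 5 | (2S)-2-[3-(tert-butyldimethylsilyloxy)-4-(3-methylbut-2-enyloxy)phenyl]-5-iodo-2,3-dihydro-4H-pyran-4-one | CC(C)=CCOc1ccc([C@@H]2CC(=O)C(I)=CO2)cc1O[Si](C)(C)C(C)(C)C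
F8 | step 5 | (2S)-2-[3-(tert-butyldimethylsilyloxy)-4-(3-methylbut-2-enyloxy)phenyl]-5-(phenylsulfanyl)-2,3-dihydro-4H-pyran-4-one | CC(C)=CCOc1ccc([C@@H]2CC(=O)C(Sc3ccccc3)=CO2)cc1O[Si](C)(C)C(C)(C)C
F9 | step 4 | ethyl 3-[3-(tert-butyldimethylsilyloxy)-4-(3-methylbut-2-enyloxy)phenyl]-3-oxopropanoate | CC(C)=CCOc1ccc(C(=O)CC(=O)OCC)cc1O[Si](C)(C)C(C)(C)C
F10 | step 4 | ethyl (3S)-3-[3-(tert-butyldimethylsilyloxy)-4-(3-methylbut-2-enyloxy)phenyl]-3-hydroxypropanoate | CC(C)=CCOc1ccc([C@@H](O)CC(=O)OCC)cc1O[Si](C)(C)C(C)(C)C
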